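## The problem

Compound 19 is an unsymmetrical biaryl of two catechol rings, each carrying an unbranched chain of eight methylenes that ends in a 2,6-dihydroxybenzoyl ketone. Ring A (hydroxyls on C1 and C2) bears ring B on C3, next to a hydroxyl, and its chain on C5, whereas ring B (hydroxyls on C4' and C5') is joined through C1', ortho to its own chain on C2'. A synthesis must therefore deliver a 1,2,3,5-substituted ring A and a 1,2,4,5-substituted ring B and make an aryl–aryl bond flanked by an oxygen on one side and a long chain on the other, a poor site for a late cross-coupling. There is no stereocentre, and the biaryl axis has only two ortho substituents, so nothing has to be controlled in three dimensions and sp3 centres of intermediates may be carried as mixtures. The sensitive groups are the eight phenols: two catechols that oxidise readily to o-quinones (and, having a CH2 para to oxygen, onward to quinone methides) and two 2-acylresorcinols, so free catechols must not meet an oxidant and the phenols are best unmasked last. The two chains are identical, so both should come from one reagent and both aroyl ends should be attached in one operation. The enabling feature is that C1 and C2 of ring A are adjacent oxygen-bearing carbons, while C3, C4, C5 and C6 carry ring B, hydrogen, the chain and hydrogen. This is the pattern of an open-chain 2-aryl-4-alkylhexanedioate whose ester carbons become C2 and C1, so reductive coupling of these two carbons closes ring A and installs both C–O groups at once.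

## Retrosynthesis

**19 to 18.** The four O–CH3 bonds on rings A and B are cut. Methyl ethers are preferred to silyl or benzyl groups because those of ring B arrive with the commercial acid 1 and survive sodium, Grignard reagents, bromine and DDQ. Precursor 18 differs from 19 only by four methyl groups. The forward step must cleave four aryl methyl ethers without harming two aryl ketones, which BBr3 does.

**18 to 16 and 17.** Both C(=O)–CH2 bonds are cut. Adding a chain organometallic to a protected resorcinol aldehyde would need protection and redox steps on each chain, whereas hydroacylation of a terminal alkene by 2,6-dihydroxybenzaldehyde 17 gives the free 2-acylresorcinol directly. The chain length fits: six methylenes plus the two alkene carbons give eight. Precursor 16 is simpler by both aroyl groups, and its chain ends are plain alkenes from one C8 reagent, 3. The forward reaction consumes two molecules of 17, one per alkene, and must be linear-selective and complete at both ends.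

**16 back to 12.** No carbon–carbon bond is cut here; ring A is taken back from the arene to the acyloin oxidation level. Tetramethyl ether 16 comes from the catechol bis-silyl ether 15 by silyl-to-methyl exchange. Compound 15 comes from the 2,3-bis(silyloxy)cyclohexa-1,3-diene 14 by loss of two hydrogens, 14 from the cyclohexane-1,2-dione 13 by double enol silylation, and 13 from the enediol bis-silyl ether 12 by a two-electron oxidation. Dehydrogenating the free dione would be shorter but would expose a free catechol to the oxidant; in the stepwise path the last dehydrogenation acts on a silyl-capped ring. The oxidants must discriminate between ring A and the two terminal alkenes.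

**12 to 11 (key disconnection).** The C1–C2 bond of ring A is cut, giving the dimethyl 2-aryl-4-alkylhexanedioate 11. Cuts at C2–C3 or C3–C4 would lead to hindered biaryl or aryl–enolate couplings. Here ring B sits on an sp3 carbon alpha to an ester, and the ring substituents are fixed by the chain connectivity. The precursor is acyclic and is built by enolate chemistry. The forward reaction must couple two ester carbons of like polarity intramolecularly and leave alkenes and aryl ethers alone.

**11 to 8 and 3.** The bond between C4 of the adipate and the octenyl chain is cut, a conjugate addition of the Grignard reagent 9 (from 3) to enoate 8. The alternative, alkylating an arylacetate with a β-branched γ-halo ester, needs a longer electrophile that is prone to cyclise. The forward step must add 1,4 faster than the organometallic removes the acidic aryl-acetate hydrogen.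

**8 to 5 and 6.** The bond between the benzylic α-carbon and the allylic CH2 is cut, an alkylation of the lithium enolate 7 of arylacetate 5 with methyl 4-bromocrotonate 6. This supplies four of the six ring A carbons, already differentiated. The forward step needs direct substitution at the allylic bromide, not conjugate addition.

**5 to 2 and 3; 2 to 1.** The aryl–CH2 bond of the ring B chain is cut, a Negishi coupling of aryl bromide 2 with the organozinc 4 made from 3. The bromine of commercial acid 1 is already ortho to the acetic acid side chain, so the ring B pattern is bought. The coupling is placed before the enolate steps so that no enoate is present. Ester 2 comes from 1 by esterification.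

## Roads not taken

Alternative 1: Ring B is cut at C1'–C2', C3'–C4' and C5'–C6'. Forward, the diyne 2-ethynyl-6-methoxy-4-(oct-7-en-1-yl)phenyl prop-2-ynoate A1 and 1,2-bis(pinacolboryl)ethyne A2 would undergo Cp*RuCl(cod)-catalysed (2+2+2) cyclotrimerisation to the bis-boryl benzochromenone A3.
- Merits: ring B is formed aromatic, its positions are fixed by the ester tether, the boryl groups are latent catechol hydroxyls, and no hindered biaryl coupling or oxidation-level adjustment of a carbocycle is needed. In this respect it is better than the chosen plan, which spends steps 6 to 9 bringing ring A to the arene.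
- Weak points: the lactone carbonyl of A3 is only the first carbon of ring B's chain, so seven methylenes and the aroyl end must be added after reductive opening, by a sequence different from that of ring A's chain. The terminal alkene of A1 is a competing partner for the ruthenacycle, and the hindered A2 is a slow third component, so diyne self-reaction is a risk. The phenol freed on lactone opening needs separate handling.
- Comparison: the chosen plan answers with both chains from one reagent (3), both ketones in one step (step 10), and a key step in which alkenes are spectators.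

Alternative 2: Ring B is cut at C2'–C3' and C6'–C1'. Forward, the aryl–alkyl alkyne A4, which already holds ring A, both aroyl ends and both chains, and 2,3-dimethoxybuta-1,3-diene A5 would combine under CoBr2(dppe), Zn and ZnI2 (dppe is 1,2-bis(diphenylphosphino)ethane). DDQ would then aromatise the cyclohexa-1,4-diene to the octa-O-methyl ether A6.
- Merits: it is the most convergent road; A6 is one deprotection from the target, and the symmetric diene removes any regiochemical question. If the cycloaddition works, this road is shorter than the chosen one.
- Weak points: the alkyne of A4 is internal and flanked by an ortho methoxy group, so it is a reluctant partner. A5 is an acid-labile bis-enol ether exposed to ZnI2. Two ketones face low-valent cobalt and zinc. The 1,2,3,5-substituted ring A must still be made beforehand, so its pattern problem is moved, not solved.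
- Comparison: the chosen plan builds that pattern from acyclic material and relies on an intramolecular ring closure that needs no metal catalyst.

Alternative 3: Ring A is cut at C3–C4 and C5–C6. Forward, the (Z)-bis(silyloxy)diene A7 carrying ring B and the nitroalkene A8 carrying the chain would undergo thermal Diels–Alder reaction. DBU and DDQ would then remove HNO2 and two hydrogens to give the catechol diester A9 after desilylation.
- Merits: it makes the same ring as the chosen plan but convergently, and after loss of HNO2 the ring is already a dihydrocatechol, so only one dehydrogenation remains. The oxidant meets a silyl-capped ring, a feature the chosen route adopts in steps 7 and 8. In A7 the aryl group is cis to the neighbouring silyloxy group and therefore points away from the s-cis diene, so the geometry itself does not hinder the cycloaddition.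
- Weak points: the two silyloxy groups make both diene termini nucleophilic and cancel each other's directing effect, so the orientation rests on the 1-aryl group alone. That group favours the required adduct, with the nitro carbon next to the aryl-bearing carbon, but the ortho chain twists ring B out of the diene plane and weakens the bias, so the 4-alkyl regioisomer remains a risk. A7 is a moisture- and acid-labile bis(silyl enol ether), and the aliphatic nitroalkene A8 is only a moderate dienophile that polymerises on heating or with base. The ester chain ends of A9 need several more steps to become 2-acylresorcinols.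
- Comparison: Alternative 3 is more convergent and more economical in oxidation steps. The chosen plan offers regiochemical certainty from the connectivity of 11, and alkene chain ends that become the ketones in one step.

Key step: step 5

Assumption: 19 has no stereocentre and its biaryl axis is taken not to give separable atropisomers, so all sp3 centres of intermediates are carried as mixtures.

## Route

Step 1
Reactants: 1 2-(2-bromo-4,5-dimethoxyphenyl)acetic acid
Product: 2 methyl 2-(2-bromo-4,5-dimethoxyphenyl)acetate
Conditions: MeOH, H2SO4 (cat.), reflux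
Reagents that add atoms: methanol, CO
Why: Fischer esterification of an unhindered arylacetic acid; the aryl bromide and aryl ethers are inert to acid in methanol.

Step 2
Reactants: 2 methyl 2-(2-bromo-4,5-dimethoxyphenyl)acetate; 3 8-bromooct-1-ene
Product: 5 methyl 2-[4,5-dimethoxy-2-(oct-7-en-1-yl)phenyl]acetate, via oct-7-en-1-ylzinc bromide 4 (not isolated)
Conditions: 3, Zn dust, LiCl, THF, 50 °C; then 2, Pd(OAc)2 (cat.), SPhos (cat.), THF, 50 °C
Reagents that add atoms: none
Why: Negishi sp2–sp3 coupling: oxidative addition of the electron-rich aryl bromide to zerovalent palladium is supported by the biaryl phosphine, the primary alkylzinc transmetallates without isomerisation, and the organozinc is too weakly basic to touch the ester or its α-hydrogens.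

Step 3
Reactants: 5 methyl 2-[4,5-dimethoxy-2-(oct-7-en-1-yl)phenyl]acetate; 6 methyl (E)-4-bromobut-2-enoate
Product: 8 dimethyl (E)-5-[4,5-dimethoxy-2-(oct-7-en-1-yl)phenyl]hex-2-enedioate (racemic), via lithium ester enolate 7 (not isolated)
Conditions: LiN(SiMe3)2, THF, −78 °C; then 6, −78 → −40 °C; aq. NH4Cl
Reagents that add atoms: none
Why: Enolate alkylation: the aryl-stabilised enolate should displace the primary allylic bromide directly at low temperature, and a cold quench with a slight excess of 6 should prevent a second deprotonation of the product; the new stereocentre is formed racemic and is later erased.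

Step 4
Reactants: 8 dimethyl (E)-5-[4,5-dimethoxy-2-(oct-7-en-1-yl)phenyl]hex-2-enedioate; 3 8-bromooct-1-ene
Product: 11 dimethyl 2-[4,5-dimethoxy-2-(oct-7-en-1-yl)phenyl]-4-(oct-7-en-1-yl)hexanedioate (mixture of diastereomers), via oct-7-en-1-ylmagnesium bromide 9 (not isolated), via trimethylsilyl ketene acetal 10 (not isolated)
Conditions: 3, Mg, THF, rt; then CuBr·SMe2 (10 mol %), Me3SiCl, THF, −78 °C, add 8, −78 → −30 °C; aq. NH4Cl
Reagents that add atoms: none
Why: Chlorosilane-accelerated conjugate addition of a Grignard reagent catalysed by monovalent copper: the organocopper adds to the enoate β-carbon and the enolate is trapped as ketene acetal 10, which should outrun deprotonation of the aryl-acetate hydrogen at −78 °C; the second stereocentre forms without control and this does not matter.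

Step 5
Reactants: 11 dimethyl 2-[4,5-dimethoxy-2-(oct-7-en-1-yl)phenyl]-4-(oct-7-en-1-yl)hexanedioate
Product: 12 3-[4,5-dimethoxy-2-(oct-7-en-1-yl)phenyl]-5-(oct-7-en-1-yl)-1,2-bis(trimethylsilyloxy)cyclohex-1-ene (mixture of diastereomers)
Conditions: Na dispersion (excess), Me3SiCl (excess), toluene, reflux, slow addition of 11 under Ar
Reagents that add atoms: chlorotrimethylsilane, C[Si](C)(C)Cl
Why: Electron transfer from sodium turns both ester groups into ketyl radical anions, which couple within the molecule and form the C1–C2 bond of ring A; loss of two methoxides gives the 1,2-dione, and two further electrons give the enediolate. The closest known reaction is the Rühlmann acyloin condensation of adipic esters to 1,2-bis(trimethylsilyloxy)cyclohexene. The six-membered ring closes by joining the two terminal acyl carbons of the six-carbon chain, formally a 6-exo attack of one ketyl on the other carbonyl. No stereocentre is created, since both new ring carbons are sp2, and the existing centres at C3 and C5 stay as a mixture until aromatisation removes them. Chlorotrimethylsilane silylates the enediolate and the expelled methoxide, so no free base remains for a Dieckmann condensation at the acidic aryl-acetate position. The step needs intramolecular coupling to win over intermolecular coupling, which slow addition to excess sodium provides, the 1,6-relation of the esters making the ring closure fast. It also needs chemoselectivity, which rests on isolated terminal alkenes and aryl methyl ethers not being reduced by sodium in toluene without a proton source or electron carrier.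

Step 6
Reactants: 12 3-[4,5-dimethoxy-2-(oct-7-en-1-yl)phenyl]-5-(oct-7-en-1-yl)-1,2-bis(trimethylsilyloxy)cyclohex-1-ene
Product: 13 3-[4,5-dimethoxy-2-(oct-7-en-1-yl)phenyl]-5-(oct-7-en-1-yl)cyclohexane-1,2-dione (mixture of diastereomers, largely enolised)
Conditions: Br2 (1.0 equiv), CH2Cl2, −78 °C; aq. NaHCO3/Na2S2O3
Reagents that add atoms: none
Why: Bromination of the doubly oxygenated alkene and loss of two Me3SiBr is the standard oxidation of acyloin bis-silyl ethers to 1,2-diones; titration with one equivalent at −78 °C should spare the much less nucleophilic terminal alkenes and ring B, whose positions para to methoxy are blocked.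

Step 7
Reactants: 13 3-[4,5-dimethoxy-2-(oct-7-en-1-yl)phenyl]-5-(oct-7-en-1-yl)cyclohexane-1,2-dione
Product: 14 1-[4,5-dimethoxy-2-(oct-7-en-1-yl)phenyl]-2,3-bis(tert-butyldimethylsilyloxy)-5-(oct-7-en-1-yl)cyclohexa-1,3-diene (racemic)
Conditions: TBSOTf (2.5 equiv), Et3N, CH2Cl2, 0 °C → rt
Reagents that add atoms: tert-butyldimethylsilyl trifluoromethanesulfonate, CC(C)(C)[Si](C)(C)OS(=O)(=O)C(F)(F)F
Why: Soft enolisation and O-silylation of a 1,2-dione to its 2,3-bis(silyloxy)-1,3-diene; each carbonyl of 13 has only one α-CH position (C3 and C6), so a single diene can form, and the aryl-bearing stereocentre disappears.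

Step 8
Reactants: 14 1-[4,5-dimethoxy-2-(oct-7-en-1-yl)phenyl]-2,3-bis(tert-butyldimethylsilyloxy)-5-(oct-7-en-1-yl)cyclohexa-1,3-diene
Product: 15 1,2-bis(tert-butyldimethylsilyloxy)-3-[4,5-dimethoxy-2-(oct-7-en-1-yl)phenyl]-5-(oct-7-en-1-yl)benzene
Conditions: DDQ (1.05 equiv), 2,4,6-collidine, toluene, 0 °C → rt
Reagents that add atoms: none
Why: DDQ dehydrogenation of a silyl dienol ether of the cyclohexa-1,3-diene type: hydride abstraction from allylic C5 or C6 of 14 gives a cation stabilised by a silyloxy group, and proton loss from the neighbouring sp3 carbon gives the arene; the catechol stays silyl-capped so one equivalent of oxidant cannot carry it on to a quinone, and the last sp3 stereocentre is removed.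

Step 9
Reactants: 15 1,2-bis(tert-butyldimethylsilyloxy)-3-[4,5-dimethoxy-2-(oct-7-en-1-yl)phenyl]-5-(oct-7-en-1-yl)benzene
Product: 16 2,3,4',5'-tetramethoxy-2',5-di(oct-7-en-1-yl)-1,1'-biphenyl
Conditions: CsF, MeI, DMF, rt, Ar
Reagents that add atoms: iodomethane, CI
Why: One-pot fluoride desilylation and Williamson methylation of aryl silyl ethers; each phenoxide is methylated as it is released, so no free catechol accumulates.

Step 10
Reactants: 16 2,3,4',5'-tetramethoxy-2',5-di(oct-7-en-1-yl)-1,1'-biphenyl; 17 2,6-dihydroxybenzaldehyde
Product: 18 1-(2,6-dihydroxyphenyl)-9-[2-[5-[9-(2,6-dihydroxyphenyl)-9-oxononyl]-2,3-dimethoxyphenyl]-4,5-dimethoxyphenyl]nonan-1-one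
Conditions: 17 (2.5 equiv), [Rh(cod)OMe]2 (cat.), BINOL-derived phosphoramidite ligand (MonoPhos type, cat.), K3PO4, THF, 70 °C
Reagents that add atoms: 2,6-dihydroxybenzaldehyde (second equivalent of 17), O=Cc1c(O)cccc1O
Why: Phenoxide-directed intermolecular alkene hydroacylation with a salicylaldehyde: the aldehyde C–H adds to monovalent rhodium to give a chelated acyl hydride of trivalent rhodium that resists decarbonylation, the terminal alkene inserts anti-Markovnikov, and reductive elimination gives the linear ketone. The two remote alkenes should react independently, each taking up one molecule of 17, so two molecules of the aldehyde are built into 18 and no other product is formed.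

Step 11
Reactants: 18 1-(2,6-dihydroxyphenyl)-9-[2-[5-[9-(2,6-dihydroxyphenyl)-9-oxononyl]-2,3-dimethoxyphenyl]-4,5-dimethoxyphenyl]nonan-1-one
Product: 19 1-(2,6-dihydroxyphenyl)-9-[2-[5-[9-(2,6-dihydroxyphenyl)-9-oxononyl]-2,3-dihydroxyphenyl]-4,5-dihydroxyphenyl]nonan-1-one
Conditions: BBr3 (excess), CH2Cl2, −78 °C → rt; then MeOH/H2O, under Ar
Reagents that add atoms: none
Why: Lewis-acid cleavage of aryl methyl ethers by BBr3; the aryl ketones and free resorcinol hydroxyls only form boron chelates that hydrolyse on work-up, and no alkene remains to add HBr.

## Compound list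

1 | 2-(2-bromo-4,5-dimethoxyphenyl)acetic acid | COc1cc(Br)c(CC(=O)O)cc1OC | starting material
2 | methyl 2-(2-bromo-4,5-dimethoxyphenyl)acetate | COC(=O)Cc1cc(OC)c(OC)cc1Br | intermediate
3 | 8-bromooct-1-ene | C=CCCCCCCBr | starting material
4 | oct-7-en-1-ylzinc bromide (not isolated) | C=CCCCCCC[Zn]Br | intermediate
5 | methyl 2-[4,5-dimethoxy-2-(oct-7-en-1-yl)phenyl]acetate | COC(=O)Cc1cc(OC)c(OC)cc1CCCCCCC=C | intermediate
6 | methyl (E)-4-bromobut-2-enoate | COC(=O)/C=C/CBr | starting material
7 | lithium enolate of 5 (not isolated) | COC(O[Li])=Cc1cc(OC)c(OC)cc1CCCCCCC=C | intermediate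
8 | dimethyl (E)-5-[4,5-dimethoxy-2-(oct-7-en-1-yl)phenyl]hex-2-enedioate (racemic) | COC(=O)/C=C/CC(C(=O)OC)c1cc(OC)c(OC)cc1CCCCCCC=C | intermediate
9 | oct-7-en-1-ylmagnesium bromide (not isolated) | C=CCCCCCC[Mg]Br | intermediate
10 | trimethylsilyl ketene acetal of 11 at the unsubstituted acetate end (not isolated, mixture of isomers) | COC(O[Si](C)(C)C)=CC(CCCCCCC=C)CC(C(=O)OC)c1cc(OC)c(OC)cc1CCCCCCC=C | intermediate
11 | dimethyl 2-[4,5-dimethoxy-2-(oct-7-en-1-yl)phenyl]-4-(oct-7-en-1-yl)hexanedioate (mixture of diastereomers) | COC(=O)CC(CCCCCCC=C)CC(C(=O)OC)c1cc(OC)c(OC)cc1CCCCCCC=C | intermediate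
12 | 3-[4,5-dimethoxy-2-(oct-7-en-1-yl)phenyl]-5-(oct-7-en-1-yl)-1,2-bis(trimethylsilyloxy)cyclohex-1-ene (mixture of diastereomers) | C[Si](C)(C)OC1=C(O[Si](C)(C)C)C(c2cc(OC)c(OC)cc2CCCCCCC=C)CC(CCCCCCC=C)C1 | intermediate
13 | 3-[4,5-dimethoxy-2-(oct-7-en-1-yl)phenyl]-5-(oct-7-en-1-yl)cyclohexane-1,2-dione (mixture of diastereomers, drawn as diketone) | O=C1CC(CCCCCCC=C)CC(c2cc(OC)c(OC)cc2CCCCCCC=C)C1=O | intermediate
14 | 1-[4,5-dimethoxy-2-(oct-7-en-1-yl)phenyl]-2,3-bis(tert-butyldimethylsilyloxy)-5-(oct-7-en-1-yl)cyclohexa-1,3-diene (racemic) | CC(C)(C)[Si](C)(C)OC1=CC(CCCCCCC=C)CC(c2cc(OC)c(OC)cc2CCCCCCC=C)=C1O[Si](C)(C)C(C)(C)C | intermediate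
15 | 1,2-bis(tert-butyldimethylsilyloxy)-3-[4,5-dimethoxy-2-(oct-7-en-1-yl)phenyl]-5-(oct-7-en-1-yl)benzene | CC(C)(C)[Si](C)(C)Oc1cc(CCCCCCC=C)cc(-c2cc(OC)c(OC)cc2CCCCCCC=C)c1O[Si](C)(C)C(C)(C)C | intermediate
16 | 2,3,4',5'-tetramethoxy-2',5-di(oct-7-en-1-yl)-1,1'-biphenyl | COc1cc(CCCCCCC=C)cc(-c2cc(OC)c(OC)cc2CCCCCCC=C)c1OC | intermediate
17 | 2,6-dihydroxybenzaldehyde | O=Cc1c(O)cccc1O | starting material
18 | 1-(2,6-dihydroxyphenyl)-9-[2-[5-[9-(2,6-dihydroxyphenyl)-9-oxononyl]-2,3-dimethoxyphenyl]-4,5-dimethoxyphenyl]nonan-1-one | COc1cc(CCCCCCCCC(=O)c2c(O)cccc2O)cc(-c2cc(OC)c(OC)cc2CCCCCCCCC(=O)c2c(O)cccc2O)c1OC | intermediate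
19 | 1-(2,6-dihydroxyphenyl)-9-[2-[5-[9-(2,6-dihydroxyphenyl)-9-oxononyl]-2,3-dihydroxyphenyl]-4,5-dihydroxyphenyl]nonan-1-one (no stereocentre) | O=C(CCCCCCCCc1cc(O)c(O)c(-c2cc(O)c(O)cc2CCCCCCCCC(=O)c2c(O)cccc2O)c1)c1c(O)cccc1O | target

## Step count and risks

Total: 11 steps. Longest linear sequence: 11 steps, from 1 to 19; compounds 3, 6 and 17 are commercial and enter directly.

**Step 5 (key step).** The aryl-acetate α-hydrogen may be removed by ketyl or alkoxide species on the sodium surface and the enolate silylated, which withdraws diester from the coupling. Intermolecular coupling may also compete if the addition is too fast. Fallback, from 11 back to 13: reduce both esters with iBu2AlH at −78 °C to the dialdehyde 2-[4,5-dimethoxy-2-(oct-7-en-1-yl)phenyl]-4-(oct-7-en-1-yl)hexanedial F1. Close the same C1–C2 bond by SmI2 pinacol cyclisation to 3-[4,5-dimethoxy-2-(oct-7-en-1-yl)phenyl]-5-(oct-7-en-1-yl)cyclohexane-1,2-diol F2. A double Swern oxidation of F2 then gives dione 13, replacing steps 5 and 6.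

**Step 3.** The enolate may add to the enoate β-carbon and the new enolate may displace bromide, closing a cyclopropane; over-alkylation is a lesser risk. Fallback, from 2 back to 8: allylate the enolate of 2 (LiN(SiMe3)2, allyl bromide) to methyl 2-(2-bromo-4,5-dimethoxyphenyl)pent-4-enoate F3. Cross-metathesis with methyl acrylate (second-generation Hoveyda–Grubbs catalyst) gives dimethyl (E)-5-(2-bromo-4,5-dimethoxyphenyl)hex-2-enedioate F4. Negishi coupling of F4 with 4 under the step 2 conditions gives 8; the octenyl alkene is absent during metathesis.

**Step 4.** The Grignard reagent may deprotonate the doubly activated C5–H or attack an ester carbonyl, and the resulting enolate may close onto the enoate. Fallback, from 5 back to 11: make the chain-bearing carbon on a substrate without acidic hydrogen. Copper-catalysed addition of 9 to furan-2(5H)-one (CuBr·SMe2, Me3SiCl) gives 4-(oct-7-en-1-yl)oxolan-2-one F5. Ring opening with Me3SiCl/NaI and then methanol gives methyl 3-(iodomethyl)undec-10-enoate F6. Alkylation of the stabilised enolate 7 with F6 in THF/DMPU gives 11, replacing steps 3 and 4.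

**Step 8.** The cationic intermediate may lose a silyl group instead of a proton, giving a partly unprotected ring that further oxidant takes to an o-quinone. DDQ may also add to the electron-rich diene. Fallback, from 13 back to 16: aromatise the dione with catalytic I2 in DMSO at 80 °C (enol iodination, loss of HI, re-oxidation of iodide by the solvent) to 3-[4,5-dimethoxy-2-(oct-7-en-1-yl)phenyl]-5-(oct-7-en-1-yl)benzene-1,2-diol F7. Methylation of F7 with MeI and K2CO3 in acetone under argon gives 16, replacing steps 7 to 9.

**Step 10.** The second alkene may fail to react, or rhodium hydride chain-walking may move an alkene inward where it no longer reacts, so that conversion stops after one hydroacylation; branched-selective insertion and aldehyde decarbonylation are further losses. Fallback, from 16 back to 19: hydrozirconate both alkenes with Cp2Zr(H)Cl and acylate the alkylzirconium species with 2,6-dimethoxybenzoyl chloride under CuBr·SMe2 catalysis. This gives 1-(2,6-dimethoxyphenyl)-9-[2-[5-[9-(2,6-dimethoxyphenyl)-9-oxononyl]-2,3-dimethoxyphenyl]-4,5-dimethoxyphenyl]nonan-1-one F8, the same structure as A6. BBr3 then removes all eight methyl groups to give 19.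

## Further compounds

F1 | step 5 | 2-[4,5-dimethoxy-2-(oct-7-en-1-yl)phenyl]-4-(oct-7-en-1-yl)hexanedial (mixture of diastereomers) | O=CCC(CCCCCCC=C)CC(C=O)c1cc(OC)c(OC)cc1CCCCCCC=C
F2 | step 5 | 3-[4,5-dimethoxy-2-(oct-7-en-1-yl)phenyl]-5-(oct-7-en-1-yl)cyclohexane-1,2-diol (mixture of diastereomers) | OC1CC(CCCCCCC=C)CC(c2cc(OC)c(OC)cc2CCCCCCC=C)C1O
F3 | step 3 | methyl 2-(2-bromo-4,5-dimethoxyphenyl)pent-4-enoate (racemic) | COC(=O)C(CC=C)c1cc(OC)c(OC)cc1Br
F4 | step 3 | dimethyl (E)-5-(2-bromo-4,5-dimethoxyphenyl)hex-2-enedioate (racemic) | COC(=O)/C=C/CC(C(=O)OC)c1cc(OC)c(OC)cc1Br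
F5 | step 4 | 4-(oct-7-en-1-yl)oxolan-2-one (racemic) | O=C1CC(CCCCCCC=C)CO1
F6 | step 4 | methyl 3-(iodomethyl)undec-10-enoate (racemic) | COC(=O)CC(CI)CCCCCCC=C
F7 | step 8 | 3-[4,5-dimethoxy-2-(oct-7-en-1-yl)phenyl]-5-(oct-7-en-1-yl)benzene-1,2-diol | Oc1cc(CCCCCCC=C)cc(-c2cc(OC)c(OC)cc2CCCCCCC=C)c1O
F8 | step 10 | 1-(2,6-dimethoxyphenyl)-9-[2-[5-[9-(2,6-dimethoxyphenyl)-9-oxononyl]-2,3-dimethoxyphenyl]-4,5-dimethoxyphenyl]nonan-1-one | COc1cc(CCCCCCCCC(=O)c2c(OC)cccc2OC)cc(-c2cc(OC)c(OC)cc2CCCCCCCCC(=O)c2c(OC)cccc2OC)c1OC
A1 | alternative 1 | 2-ethynyl-6-methoxy-4-(oct-7-en-1-yl)phenyl prop-2-ynoate | C#CC(=O)Oc1c(OC)cc(CCCCCCC=C)cc1C#C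
A2 | alternative 1 | 1,2-bis(4,4,5,5-tetramethyl-1,3,2-dioxaborolan-2-yl)ethyne | CC1(C)OB(C#CB2OC(C)(C)C(C)(C)O2)OC1(C)C
A3 | alternative 1 | 4-methoxy-2-(oct-7-en-1-yl)-8,9-bis(4,4,5,5-tetramethyl-1,3,2-dioxaborolan-2-yl)-6H-benzo[c]chromen-6-one | C=CCCCCCCc1cc(OC)c2OC(=O)c3cc(B4OC(C)(C)C(C)(C)O4)c(B4OC(C)(C)C(C)(C)O4)cc3-c2c1
A4 | alternative 2 | 1-(2,6-dimethoxyphenyl)-11-[5-[9-(2,6-dimethoxyphenyl)-9-oxononyl]-2,3-dimethoxyphenyl]undec-10-yn-1-one | COc1cc(CCCCCCCCC(=O)c2c(OC)cccc2OC)cc(C#CCCCCCCCCC(=O)c2c(OC)cccc2OC)c1OC
A5 | alternative 2 | 2,3-dimethoxybuta-1,3-diene | C=C(OC)C(OC)=C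
A6 | alternative 2 | 1-(2,6-dimethoxyphenyl)-9-[2-[5-[9-(2,6-dimethoxyphenyl)-9-oxononyl]-2,3-dimethoxyphenyl]-4,5-dimethoxyphenyl]nonan-1-one | COc1cc(CCCCCCCCC(=O)c2c(OC)cccc2OC)cc(-c2cc(OC)c(OC)cc2CCCCCCCCC(=O)c2c(OC)cccc2OC)c1OC
A7 | alternative 3 | methyl 9-[2-[(1Z)-2,3-bis(trimethylsilyloxy)buta-1,3-dien-1-yl]-4,5-dimethoxyphenyl]nonanoate | COC(=O)CCCCCCCCc1cc(OC)c(OC)cc1/C=C(\O[Si](C)(C)C)C(O[Si](C)(C)C)=C
A8 | alternative 3 | methyl (E)-11-nitroundec-10-enoate | COC(=O)CCCCCCCC/C=C/[N+](=O)[O-]
A9 | alternative 3 | methyl 9-[3,4-dihydroxy-5-[4,5-dimethoxy-2-(9-methoxy-9-oxononyl)phenyl]phenyl]nonanoate | COC(=O)CCCCCCCCc1cc(O)c(O)c(-c2cc(OC)c(OC)cc2CCCCCCCCC(=O)OC)c1
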